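The runs are calculated from invented constants, noise included.

- The ratio I began with was target gained per solid substrate lost, read at 2.5 d, since that ratio can be taken straight from the readings.

| setting | violet | red | flask |
|---|---|---|---|
| solid substrate | 0.097 M | 0.097 M | 0.097 M |
| coupling partner | 0.41 M | 0.64 M | 0.291 M |
| remark | run made earlier | run made earlier |  |
| time |  |  | 2.5 d |

| run | time / d | target / % | solid substrate / % |
|---|---|---|---|
| violet | 0.167 | 1.2 | 95.1 |
| violet | 0.500 | 5.0 | 82.5 |
| violet | 0.833 | 12.1 | 73.6 |
| violet | 1.25 | 19.1 | 61.3 |
| violet | 1.67 | 26.2 | 50.4 |
| violet | 2.50 | 37.1 | 27.3 |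
| violet | 3.00 | 42.0 | 12.4 |
| red | 0.167 | 1.2 | 93.4 |
| red | 0.500 | 8.5 | 82.4 |
| red | 0.833 | 15.1 | 71.5 |
| red | 1.25 | 24.6 | 57.7 |
| red | 1.67 | 34.7 | 46.6 |
| red | 2.50 | 48.8 | 20.4 |
| red | 3.00 | 55.3 | 4.5 |

(standard deviation of a reading: 0.5 percentage points)
- solid, in amounts per volume of the solution: solid substrate
- at the start none of the solid substrate is in solution
- zeta: doubling the dissolution coefficient of the solid substrate, all else as stated
- theta: doubling the amount of coupling partner, all else as stated
- beta: doubling the solubility of the solid substrate, all else as stated
- target at 2.5 d, in percent of the solid substrate charged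
- the change that raises the amount of target at 2.5 d, in percent of the solid substrate charged most ("none" if none brings more than 2 percentage points) (zeta / theta / beta / none)
- amount of target at 2.5 d, in percent of the solid substrate charged, after beta

- I kept the books in solid substrate, the limiting reagent, because the flask holds more coupling partner than solid substrate.
- In the violet run at 2.50 d, 27.3% stayed solid, 37.1% was target, and 35.6% had no entry yet. The ratio was therefore 0.510.
- In the red run, the entries were 20.4%, 48.8% and 30.8%, so the ratio rose to 0.613.
- I read this as a selectivity, c(coupling partner)/(c(coupling partner) + K). The violet run gave K = 0.393 M and the red run 0.404 M, so I took 0.399 M.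
- For the flask, this gave a target share of lost solid at 2.5 d of 0.422. Borrowing the violet loss, my own reckoning was 30.7%.
- The forecast said 30% (27% to 33%), theta as the best change, and 38% after beta (32% to 46%), reasoning “so a competing loss exists”.
- The flask gave 29.6%, theta with a gain of 16 percentage points, and 39.0% after beta.

    dissolved substrate + coupling partner → target (k = 0.160 M⁻¹ h⁻¹)
    solid substrate ⇌ dissolved substrate, rate k2*(cs2 - [dissolved substrate]) while solid is left; crystals form when [dissolved substrate] > cs2 (solubility = 43.0 mM, k = 0.0390 h⁻¹)
    dissolved substrate + target → side product (k = 0.690 M⁻¹ h⁻¹)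

- The flask's books closed at 100%: solid substrate 32.1%, dissolved substrate 17.7%, target 29.6% and side product 20.6%, each side product counting as two. The share has no entry for dissolved substrate or side product, yet the flask's ratio was 0.436 against 0.422. Part of the target missing from the charge lay in the loss of dissolved substrate + target to side product and part in the time given: without that loss the flask held 43.3% at 2.5 d, and with it the flask held 40.7% at 25.0 d.
- I then carried the share, read at 2.5 d, to the same flask read at 4.00 d: with solid substrate at 0%, it gave 42.2% target. The computed value for that later reading was 38.9%, which is less.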